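**Retrosynthetic overview**
1. Target 12 (2,3,4,6-tetrabromo-1H-indole) is traced back to N-mesyl-2,4,6-tribromoindole 10 by N-desulfonylation and electrophilic bromination at C3.
2. The strategy rests on C2 of the pyrrole ring carrying both N1 and a bromine. C2 is therefore derived from the CBr2 carbon of the 2-(2,2-dibromovinyl) N-mesylanilide 8, which keeps one bromine when N1 displaces the other (N1–C2 disconnection, no metal).
3. Anilide 8 comes from 2,4-dibromo-6-nitrobenzaldehyde 3 by Ramirez olefination, nitro reduction and mesylation; 3 comes from nitrotoluene 1 by enamine formation and periodate cleavage.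
4. Ring order: the benzene ring with the C4 and C6 bromines is bought in; the pyrrole ring is the only ring formed (step 5).

Key step: step 5

Assumption: the target has no stereogenic element, so no enantiocontrol is needed; 1,5-dibromo-2-methyl-3-nitrobenzene is taken as a catalogue compound (otherwise accessible by ring bromination of 4-bromo-2-nitrotoluene).

**Route**

Step 1
Reactants: 1 1,5-dibromo-2-methyl-3-nitrobenzene
Product: 3 2,4-dibromo-6-nitrobenzaldehyde, via dimethylamino enamine 2 (not isolated)
Conditions: DMF-DMA (3 equiv), DMF, 120 °C; then NaIO4 (3 equiv), DMF/H2O 1:1, 0 °C to rt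
Reagents that add atoms: N,N-dimethylformamide dimethyl acetal, COC(OC)N(C)C (supplies the CH–NMe2 unit of intermediate 2 only); sodium periodate, [Na+].[O-]I(=O)(=O)=O (aldehyde oxygen)
Why: The methyl group, acidified by the ortho nitro group and the ring bromines, should condense with the formamide acetal to the push–pull enamine (first stage of a Leimgruber–Batcho sequence), whose electron-rich C=C bond is then cleaved by periodate to the aryl aldehyde and DMF (oxidative enamine cleavage), with nitro and aryl bromides inert.

Step 2
Reactants: 3 2,4-dibromo-6-nitrobenzaldehyde; 4 carbon tetrabromide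
Product: 5 1,5-dibromo-2-(2,2-dibromoethenyl)-3-nitrobenzene
Conditions: CBr4 (2 equiv), PPh3 (4 equiv), CH2Cl2, 0 °C to rt
Reagents that add atoms: carbon tetrabromide (4), BrC(Br)(Br)Br
Why: Ramirez gem-dibromoolefination (first stage of the Corey–Fuchs sequence), in which the ylide Ph3P=CBr2 formed from PPh3 and CBr4 should undergo a Wittig reaction with the electron-poor aldehyde at a temperature where the phosphine attacks neither the nitro group nor the aryl bromides.

Step 3
Reactants: 5 1,5-dibromo-2-(2,2-dibromoethenyl)-3-nitrobenzene
Product: 6 3,5-dibromo-2-(2,2-dibromoethenyl)aniline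
Conditions: SnCl2·2H2O (5 equiv), EtOH, 75 °C; aq NaHCO3 work-up
Reagents that add atoms: none
Why: Chemoselective nitro reduction with tin(II) chloride, which reduces ArNO2 by electron and proton transfer and leaves aryl and vinyl C–Br bonds untouched, as is usual for 2-(2,2-dibromovinyl)nitroarenes.

Step 4
Reactants: 6 3,5-dibromo-2-(2,2-dibromoethenyl)aniline; 7 methanesulfonyl chloride
Product: 8 N-[3,5-dibromo-2-(2,2-dibromoethenyl)phenyl]methanesulfonamide
Conditions: MsCl (1.2 equiv), pyridine, CH2Cl2, 0 °C to rt
Reagents that add atoms: methanesulfonyl chloride (7), CS(=O)(=O)Cl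
Why: N-sulfonylation of the aniline with pyridine as a weak base, which leaves the product sulfonamide largely un-ionised so that mono-mesylation is favoured, and which makes the N–H acidic enough for the carbonate-promoted closure.

Step 5
Reactants: 8 N-[3,5-dibromo-2-(2,2-dibromoethenyl)phenyl]methanesulfonamide
Product: 10 2,4,6-tribromo-1-(methylsulfonyl)-1H-indole, via bromoalkyne sulfonamide 9 (not isolated)
Conditions: Cs2CO3 (2.5 equiv), DMF (0.05 M), 60–80 °C, N2
Reagents that add atoms: none
Why: Cesium carbonate should ionise the sulfonamide and remove HBr from the ArCH=CBr2 unit by anti-elimination to give bromoalkyne 9; the nitrogen anion then adds to the bromine-bearing alkyne carbon and the resulting C3 vinyl anion is protonated by hydrogen carbonate, so that N1–C2 forms with the C2 bromine retained (direct addition–elimination at the CBr2 carbon would converge on the same product). The closest known reaction type is the metal-free, base-promoted cyclisation of N-sulfonyl-2-(gem-dibromovinyl)anilines to 2-bromoindoles, with the phenol to 2-bromobenzofuran closure as its oxygen analogue. The pyrrole ring closes in the 5-endo-dig mode (5-endo-trig on the direct pathway). No stereocentre is formed. The step needs chemoselectivity for the vinylic/alkynyl C–Br carbon over the two aryl bromides and retention of the C2 bromine; this is secured by the absence of any transition metal and by the aryl bromides being mutually meta and lacking an ortho/para acceptor for SNAr. Regioselectivity for the bromine-bearing carbon is enforced geometrically, since attack at the aryl-bound alkyne carbon would require a 4-exo closure.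

Step 6
Reactants: 10 2,4,6-tribromo-1-(methylsulfonyl)-1H-indole
Product: 11 2,3,4,6-tetrabromo-1-(methylsulfonyl)-1H-indole
Conditions: Br2 (1.2 equiv), AcOH/CH2Cl2, rt to 40 °C; aq Na2S2O3
Reagents that add atoms: bromine, BrBr
Why: Electrophilic aromatic bromination at C3, the only free pyrrole position and still the most nucleophilic carbon of an N-sulfonylindole (the cation is stabilised by N1 and the C2 bromine lone pairs), while the dibrominated benzo ring is far less reactive.

Step 7
Reactants: 11 2,3,4,6-tetrabromo-1-(methylsulfonyl)-1H-indole
Product: 12 2,3,4,6-tetrabromo-1H-indole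
Conditions: LiOH·H2O (3 equiv), THF/H2O 3:1, rt to 45 °C; aq NH4Cl (neutral quench)
Reagents that add atoms: none
Why: N-desulfonylation by hydroxide attack at sulfur (or sulfene-type E1cB loss), which should be easy because the tetrabromoindolide is a well-stabilised leaving group, under conditions that leave all four C–Br bonds intact; the neutral quench avoids acid-promoted loss of the 2-bromo group.

**Compound list**
1 | 1,5-dibromo-2-methyl-3-nitrobenzene | Cc1c(Br)cc(Br)cc1[N+](=O)[O-] | starting material
2 | (E)-2-(2,4-dibromo-6-nitrophenyl)-N,N-dimethylethen-1-amine | CN(C)/C=C/c1c(Br)cc(Br)cc1[N+](=O)[O-] | intermediate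
3 | 2,4-dibromo-6-nitrobenzaldehyde | O=Cc1c(Br)cc(Br)cc1[N+](=O)[O-] | intermediate
4 | carbon tetrabromide | BrC(Br)(Br)Br | starting material
5 | 1,5-dibromo-2-(2,2-dibromoethenyl)-3-nitrobenzene | BrC(Br)=Cc1c(Br)cc(Br)cc1[N+](=O)[O-] | intermediate
6 | 3,5-dibromo-2-(2,2-dibromoethenyl)aniline | Nc1cc(Br)cc(Br)c1C=C(Br)Br | intermediate
7 | methanesulfonyl chloride | CS(=O)(=O)Cl | starting material
8 | N-[3,5-dibromo-2-(2,2-dibromoethenyl)phenyl]methanesulfonamide | CS(=O)(=O)Nc1cc(Br)cc(Br)c1C=C(Br)Br | intermediate
9 | N-[3,5-dibromo-2-(bromoethynyl)phenyl]methanesulfonamide | CS(=O)(=O)Nc1cc(Br)cc(Br)c1C#CBr | intermediate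
10 | 2,4,6-tribromo-1-(methylsulfonyl)-1H-indole | CS(=O)(=O)n1c(Br)cc2c(Br)cc(Br)cc21 | intermediate
11 | 2,3,4,6-tetrabromo-1-(methylsulfonyl)-1H-indole | CS(=O)(=O)n1c(Br)c(Br)c2c(Br)cc(Br)cc21 | intermediate
12 | 2,3,4,6-tetrabromo-1H-indole | Brc1cc(Br)c2c(Br)c(Br)[nH]c2c1 | target

**Step count:** 7 steps in total; longest linear sequence 7 steps.

**Steps most likely to fail**

1. Step 5 (key step). The closure may stall after dehydrobromination, lose the alkynyl bromine through halophilic attack, or be outrun by intermolecular N–C bond formation. The fallback sets out from 1 and returns at 12, and gives up the closure onto the dibromoalkene. Compound 1 is condensed with DMF-DMA to enamine 2 as in step 1, but 2 is then reduced with iron powder in acetic acid (Leimgruber–Batcho reductive cyclisation) to 4,6-dibromo-1H-indole F1. NBS (1 equiv, DMF, 0 °C) should brominate C3 to give 3,4,6-tribromo-1H-indole F2, and a second equivalent of NBS should brominate C2 to give 12. Both pyrrole bromines are then installed by electrophilic substitution.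

2. Step 6. Substitution at C3 may be sluggish, because the ring is deactivated by the N-sulfonyl group and three bromines and the peri bromine at C4 hinders approach. The fallback sets out from 10 and returns at 12 by reversing the order of the last two operations. Compound 10 is first desulfonylated (LiOH, THF/H2O) to 2,4,6-tribromo-1H-indole F3, whose free-NH pyrrole ring is far more nucleophilic. F3 is then brominated at C3 with NBS (1.0 equiv, DMF, 0 °C, acid-free) to give 12 directly.

3. Step 1. Condensation at a methyl group flanked by two ortho substituents may be slow and incomplete, so that thermal decomposition of the acetal competes. The fallback sets out from 1 and returns at 3. Benzylic radical bromination (NBS, AIBN, PhCF3, reflux) should give 1,5-dibromo-2-(bromomethyl)-3-nitrobenzene F4, and Kornblum oxidation (DMSO, NaHCO3, 90 °C) should convert it into aldehyde 3.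

**Further compounds**
F1 | step 5 | 4,6-dibromo-1H-indole | Brc1cc(Br)c2cc[nH]c2c1
F2 | step 5 | 3,4,6-tribromo-1H-indole | Brc1cc(Br)c2c(Br)c[nH]c2c1
F3 | step 6 | 2,4,6-tribromo-1H-indole | Brc1cc(Br)c2cc(Br)[nH]c2c1
F4 | step 1 | 1,5-dibromo-2-(bromomethyl)-3-nitrobenzene | BrCc1c(Br)cc(Br)cc1[N+](=O)[O-]
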